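**Plan**
1. Retrosynthesis: the first cut is the C(sp2)–C(sp3) bond between the alkene carbon remote from the alkyne and its neighbouring CH2. It splits the target into a 5-(buta-1,3-diynyl)oxolane and a (5Z,7Z)-8-bromoocta-5,7-dienyl triflate. Later cuts are the diyne sp–sp bond, the alkyne carbon, the ring C–O bond at the alkynyl-bearing carbon, the epoxide-opening C–C bond, and the C5=C6 alkene of the bromodiene.
2. Enabling feature: the C≡C–CH=CH unit on C5 of the oxolane ring is a buta-1,3-diyne whose terminal triple bond has taken up H and a primary alkyl group on the same face (E-alkene). The CH2 being joined stands in a hex-5-enyl relation to the bromodiene, so a polar, copper-only union is called for.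
3. Forward: epoxide opening gives a dienol; a cobalt-catalysed aerobic cyclisation closes the oxolane ring (the only ring); the pentenyl arm becomes the methyl butanoate by ozonolysis; CH2OH becomes the terminal diyne. The bromodienyl triflate is made separately by a Wittig reaction, and the two halves are joined in the last step.
4. Stereochemistry: C2 of the oxolane comes from the (S)-epoxide; C5 from the 2,5-trans selectivity of the oxidative cyclisation; the 3E alkene from syn-hydrocupration; the 9Z,11Z diene from ethyl (Z)-3-bromoacrylate and a salt-free Wittig reaction.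

Key step: step 12

Remark: the target is read as the trans-(2R,5S)-2,5-disubstituted oxolane; (S)-2-(but-3-en-1-yl)oxirane is taken as a purchasable enantiopure epoxide (otherwise from hydrolytic kinetic resolution of the racemate).

Step 1
Reactants: 1 (S)-2-(but-3-en-1-yl)oxirane; 2 but-3-en-1-ylmagnesium bromide
Product: 3 (R)-deca-1,9-dien-5-ol
Conditions: CuI (copper iodide, 10 mol%), THF, −30 → 0 °C; aqueous NH4Cl
Reagents that add atoms: none
Why: Copper-catalysed SN2 opening of the terminal epoxide at its CH2 carbon by the Grignard reagent leaves the stereocentre untouched, so the (S)-epoxide should give the (R)-alcohol (the descriptor changes only through the priority rules).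

Step 2
Reactants: 3 (R)-deca-1,9-dien-5-ol
Product: 4 [(2S,5R)-5-(pent-4-en-1-yl)oxolan-2-yl]methanol
Conditions: Co(modp)2 (10 mol%; modp = 1-morpholinocarbamoyl-4,4-dimethylpentane-1,3-dionate; divalent cobalt), O2 (1 atm), tBuOOH, iPrOH, 55 °C
Reagents that add atoms: dioxygen, O=O
Why: In this Mukaiyama aerobic oxidative cyclisation the cobalt-bound alkoxide should close 5-exo onto the butenyl alkene with the pentenyl group pseudo-equatorial, which sets the new CH2OH-bearing ring carbon trans to the existing one, and the primary radical is trapped by O2 and reduced to the alcohol, while the pentenyl alkene would need a slower 6-exo closure.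

Step 3
Reactants: 4 [(2S,5R)-5-(pent-4-en-1-yl)oxolan-2-yl]methanol
Product: 5 methyl 4-[(2R,5S)-5-(hydroxymethyl)oxolan-2-yl]butanoate
Conditions: O3, NaOH (2.5 M in MeOH), CH2Cl2, −78 °C
Reagents that add atoms: ozone, [O-][O+]=O; methanol, CO
Why: Ozonolysis in methanolic NaOH should oxidise the cleavage fragments (aldehyde hemiacetal and methoxy hydroperoxide) directly to the methyl ester, so the terminal alkene becomes CO2Me in one operation, while the primary alcohol and the ring ether react far more slowly with ozone at −78 °C.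

Step 4
Reactants: 5 methyl 4-[(2R,5S)-5-(hydroxymethyl)oxolan-2-yl]butanoate
Product: 6 methyl 4-[(2R,5S)-5-formyloxolan-2-yl]butanoate
Conditions: Dess–Martin periodinane, NaHCO3, CH2Cl2, 0 °C → rt
Reagents that add atoms: none
Why: Dess–Martin oxidation converts the primary alcohol into the aldehyde under buffered, non-basic conditions that should neither epimerise the alpha-alkoxy centre nor touch the ester.

Step 5
Reactants: 6 methyl 4-[(2R,5S)-5-formyloxolan-2-yl]butanoate
Product: 7 methyl 4-[(2R,5S)-5-ethynyloxolan-2-yl]butanoate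
Conditions: Ohira–Bestmann reagent, K2CO3, MeOH, 0 °C → rt
Reagents that add atoms: dimethyl (1-diazo-2-oxopropyl)phosphonate, CC(=O)C(=[N+]=[N-])P(=O)(OC)OC
Why: Seyferth–Gilbert homologation with the Ohira–Bestmann reagent converts the aldehyde into the terminal alkyne in methanol, where the methyl ester can only exchange with itself, and the mild carbonate base should leave the alpha-alkoxy centre intact.

Step 6
Reactants: 7 methyl 4-[(2R,5S)-5-ethynyloxolan-2-yl]butanoate; 8 (bromoethynyl)tri(propan-2-yl)silane
Product: 9 methyl 4-[(2R,5S)-5-{4-[tri(propan-2-yl)silyl]buta-1,3-diyn-1-yl}oxolan-2-yl]butanoate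
Conditions: CuCl (5 mol%), NH2OH·HCl, n-BuNH2 (30% aq.), CH2Cl2, 0 °C
Reagents that add atoms: none
Why: Cadiot–Chodkiewicz coupling of the copper acetylide of 7 with the 1-bromoalkyne should give the unsymmetrical 1,3-diyne, the bulky silyl group suppressing homocoupling.

Step 7
Reactants: 9 methyl 4-[(2R,5S)-5-{4-[tri(propan-2-yl)silyl]buta-1,3-diyn-1-yl}oxolan-2-yl]butanoate
Product: 10 methyl 4-[(2R,5S)-5-(buta-1,3-diyn-1-yl)oxolan-2-yl]butanoate
Conditions: Bu4NF, AcOH, THF, 0 °C; kept in solution and used at once
Reagents that add atoms: none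
Why: Fluoride-induced cleavage of the C(sp)–Si bond, buffered with acetic acid so that the diynyl anion is protonated at once, should free the terminal diyne without harming the ester.

Step 8
Reactants: 11 [(5-bromopentyl)oxy](tert-butyl)dimethylsilane
Product: 12 {5-[(tert-butyldimethylsilyl)oxy]pentyl}triphenylphosphonium bromide
Conditions: PPh3, K2CO3 (trace), MeCN, 80 °C
Reagents that add atoms: triphenylphosphine, c1ccc(cc1)P(c1ccccc1)c1ccccc1
Why: SN2 quaternisation of triphenylphosphine by the primary bromide gives the Wittig salt, the trace of base guarding the silyl ether against adventitious HBr.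

Step 9
Reactants: 12 {5-[(tert-butyldimethylsilyl)oxy]pentyl}triphenylphosphonium bromide; 13 ethyl (Z)-3-bromoprop-2-enoate
Product: 16 {[(5Z,7Z)-8-bromoocta-5,7-dien-1-yl]oxy}(tert-butyl)dimethylsilane, via (Z)-3-bromoprop-2-enal 14 (not isolated), via phosphonium ylide 15 (not isolated)
Conditions: 13, iBu2AlH (1.0 equiv), CH2Cl2, −78 °C; the cold solution is added to 15 (from 12, NaN(SiMe3)2, THF, −78 °C); −78 → 0 °C, dark
Reagents that add atoms: none
Why: iBu2AlH should stop at the aldehyde oxidation level at −78 °C with the Z geometry retained, and the salt-free unstabilised ylide should add to the aldehyde under kinetic control (Z-selective Wittig olefination) faster than the enal can isomerise, giving the Z,Z-bromodiene.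

Step 10
Reactants: 16 {[(5Z,7Z)-8-bromoocta-5,7-dien-1-yl]oxy}(tert-butyl)dimethylsilane
Product: 17 (5Z,7Z)-8-bromoocta-5,7-dien-1-ol
Conditions: pyridinium p-toluenesulfonate (cat.), MeOH, rt, dark
Reagents that add atoms: none
Why: Acid-catalysed methanolysis removes the primary silyl ether without base, which the Z-bromodiene would not tolerate (loss of HBr).

Step 11
Reactants: 17 (5Z,7Z)-8-bromoocta-5,7-dien-1-ol
Product: 18 (5Z,7Z)-8-bromoocta-5,7-dien-1-yl trifluoromethanesulfonate
Conditions: Tf2O, 2,6-lutidine, CH2Cl2, −78 °C; short silica plug, used at once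
Reagents that add atoms: trifluoromethanesulfonic anhydride, O=S(=O)(OS(=O)(=O)C(F)(F)F)C(F)(F)F
Why: O-Sulfonylation of the primary alcohol with triflic anhydride and a hindered pyridine base gives the primary triflate needed as the SN2 electrophile.

Step 12
Reactants: 10 methyl 4-[(2R,5S)-5-(buta-1,3-diyn-1-yl)oxolan-2-yl]butanoate; 18 (5Z,7Z)-8-bromoocta-5,7-dien-1-yl trifluoromethanesulfonate
Product: 19 methyl 4-[(2R,5S)-5-[(3E,9Z,11Z)-12-bromododeca-3,9,11-trien-1-yn-1-yl]oxolan-2-yl]butanoate
Conditions: (SIPr)CuOTf (10 mol%; SIPr = 1,3-bis(2,6-diisopropylphenyl)imidazolidin-2-ylidene; monovalent copper), (HMe2Si)2O (about 1 equiv of hydride), CsF, 1,4-dioxane, 45 °C, dark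
Reagents that add atoms: none
Why: Proposed new method: (SIPr)Cu–H, formed from (SIPr)CuOTf, CsF and the disiloxane, should add syn across the terminal triple bond of diyne 10 with copper on the unsubstituted terminal carbon, and the resulting (E)-enynyl copper should be alkylated with retention by the primary triflate 18 in a fluoride-assisted SN2 step that releases the catalyst. The closest known reaction type is the copper hydride-catalysed anti-Markovnikov hydroalkylation of simple terminal alkynes with primary alkyl triflates, which has not been shown at the terminus of a conjugated 1,3-diyne. No ring is closed and no stereocentre is formed; the E geometry of the new alkene follows from syn-hydrocupration and stereoretentive C–C bond formation, and the two oxolane stereocentres are spectators. The step needs site selectivity for the terminal over the internal triple bond, which the steric demand of the carbene ligand and the C–H terminus should secure, and it needs the enyne product not to be reduced further, which the near-stoichiometric hydride and the disubstituted alkene and alkyne of the product should secure. Because the C–C bond forms by a two-electron displacement at the CH2–OTf carbon, the hex-5-enyl relation between that carbon and the bromodiene cannot lead to radical 5-exo cyclisation, and in the absence of zerovalent palladium or nickel the C(sp2)–Br bond and the Z,Z geometry should survive.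

**Compound list**
1 | (S)-2-(but-3-en-1-yl)oxirane | C=CCC[C@H]1CO1 | starting material
2 | but-3-en-1-ylmagnesium bromide | C=CCC[Mg]Br | starting material
3 | (R)-deca-1,9-dien-5-ol | C=CCCC[C@@H](O)CCC=C | intermediate
4 | [(2S,5R)-5-(pent-4-en-1-yl)oxolan-2-yl]methanol | C=CCCC[C@@H]1CC[C@@H](CO)O1 | intermediate
5 | methyl 4-[(2R,5S)-5-(hydroxymethyl)oxolan-2-yl]butanoate | COC(=O)CCC[C@@H]1CC[C@@H](CO)O1 | intermediate
6 | methyl 4-[(2R,5S)-5-formyloxolan-2-yl]butanoate | COC(=O)CCC[C@@H]1CC[C@@H](C=O)O1 | intermediate
7 | methyl 4-[(2R,5S)-5-ethynyloxolan-2-yl]butanoate | COC(=O)CCC[C@@H]1CC[C@@H](C#C)O1 | intermediate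
8 | (bromoethynyl)tri(propan-2-yl)silane | BrC#C[Si](C(C)C)(C(C)C)C(C)C | starting material
9 | methyl 4-[(2R,5S)-5-{4-[tri(propan-2-yl)silyl]buta-1,3-diyn-1-yl}oxolan-2-yl]butanoate | COC(=O)CCC[C@@H]1CC[C@@H](C#CC#C[Si](C(C)C)(C(C)C)C(C)C)O1 | intermediate
10 | methyl 4-[(2R,5S)-5-(buta-1,3-diyn-1-yl)oxolan-2-yl]butanoate | COC(=O)CCC[C@@H]1CC[C@@H](C#CC#C)O1 | intermediate
11 | [(5-bromopentyl)oxy](tert-butyl)dimethylsilane | CC(C)(C)[Si](C)(C)OCCCCCBr | starting material
12 | {5-[(tert-butyldimethylsilyl)oxy]pentyl}triphenylphosphonium bromide | CC(C)(C)[Si](C)(C)OCCCCC[P+](c1ccccc1)(c1ccccc1)c1ccccc1.[Br-] | intermediate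
13 | ethyl (Z)-3-bromoprop-2-enoate | CCOC(=O)/C=C\Br | starting material
14 | (Z)-3-bromoprop-2-enal | O=C/C=C\Br | intermediate
15 | {5-[(tert-butyldimethylsilyl)oxy]pentylidene}triphenylphosphorane | CC(C)(C)[Si](C)(C)OCCCCC=P(c1ccccc1)(c1ccccc1)c1ccccc1 | intermediate
16 | {[(5Z,7Z)-8-bromoocta-5,7-dien-1-yl]oxy}(tert-butyl)dimethylsilane | CC(C)(C)[Si](C)(C)OCCCC/C=C\C=C/Br | intermediate
17 | (5Z,7Z)-8-bromoocta-5,7-dien-1-ol | OCCCC/C=C\C=C/Br | intermediate
18 | (5Z,7Z)-8-bromoocta-5,7-dien-1-yl trifluoromethanesulfonate | O=S(=O)(OCCCC/C=C\C=C/Br)C(F)(F)F | intermediate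
19 | methyl 4-[(2R,5S)-5-[(3E,9Z,11Z)-12-bromododeca-3,9,11-trien-1-yn-1-yl]oxolan-2-yl]butanoate | COC(=O)CCC[C@@H]1CC[C@@H](C#C/C=C/CCCC/C=C\C=C/Br)O1 | target

**Step count and risks**
Total step count: 12. Longest linear sequence: 8 (steps 1 to 7, then step 12); the triflate branch is 4 steps (8 to 11).

Steps most likely to fail:

Step 12 (Proposed new method). The hydroalkylation may fail in four ways: deprotonation of the acidic diyne C–H to an inert copper diynide, hydrocupration at the internal triple bond, over-reduction of the enyne product, or fluoride-induced loss of HBr from the Z-bromodiene. The fallback makes the same bond by a B-alkyl Suzuki–Miyaura coupling, in which the CH2 carbon is again joined by a two-electron pathway; it sets out from 10 and 13 and comes back to the route at 19. Diyne 10 is hydrozirconated at its terminal triple bond with Cp2Zr(H)Cl (THF, rt) to give chlorobis(cyclopentadienyl)[(E)-4-{(2S,5R)-5-(4-methoxy-4-oxobutyl)oxolan-2-yl}but-1-en-3-yn-1-yl]zirconium F1 in solution, and cleavage of F1 with I2 gives methyl 4-[(2R,5S)-5-[(E)-4-iodobut-3-en-1-yn-1-yl]oxolan-2-yl]butanoate F2 with retention of the E geometry. Ester 13 is reduced to 14 as in step 9, and the cold solution is added at −78 °C to triphenyl(pent-4-en-1-ylidene)phosphorane F3 in THF, made from purchased (pent-4-en-1-yl)triphenylphosphonium bromide and NaN(SiMe3)2; the Z-selective Wittig reaction should give (1Z,3Z)-1-bromoocta-1,3,7-triene F4 as a volatile oil. 9-Borabicyclo[3.3.1]nonane (1.0 equiv, THF, 0 °C → rt) should add only to the monosubstituted terminal alkene of F4 and give 9-[(5Z,7Z)-8-bromoocta-5,7-dien-1-yl]-9-borabicyclo[3.3.1]nonane F5 in solution. Coupling of F5 with F2 (PdCl2(dppf), dppf = 1,1'-bis(diphenylphosphino)ferrocene, divalent palladium precatalyst, AsPh3, Cs2CO3, DMF–THF–H2O, rt, dark) should give 19, the C(sp2)–I bond undergoing oxidative addition ahead of the C(sp2)–Br bond.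

Step 9. The β-bromo enal may isomerise from Z to E before or during the olefination, or the ylide may attack the β-carbon by addition–elimination. The fallback builds the bromoalkene from an alkyne instead; it sets out from 12 (through its ylide 15) and comes back at 16. Ylide 15 is condensed at −78 °C with 3-(trimethylsilyl)prop-2-ynal in a Z-selective Wittig reaction to give tert-butyldimethyl{[(Z)-8-(trimethylsilyl)oct-5-en-7-yn-1-yl]oxy}silane F6 as the enyne. Bromodesilylation of F6 with N-bromosuccinimide and catalytic AgNO3 in acetone gives {[(Z)-8-bromooct-5-en-7-yn-1-yl]oxy}(tert-butyl)dimethylsilane F7 without touching the alkene. Syn-hydroboration of the bromoalkyne of F7 with dicyclohexylborane gives [(1Z,3Z)-1-bromo-8-{[tert-butyl(dimethyl)silyl]oxy}octa-1,3-dien-1-yl]dicyclohexylborane F8 in solution, and protonolysis of the C–B bond of F8 with acetic acid (retention) gives 16.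

Step 2. Cobalt-mediated oxidation or hydration of the remote pentenyl alkene may compete with the directed cyclisation, and over-oxidation of the new primary alcohol is possible. The fallback closes the ring by halocyclisation; it sets out from 3 and comes back at 4. Iodoetherification (I2, NaHCO3, MeCN, 0 °C; 5-exo) gives (2S,5R)-2-(iodomethyl)-5-(pent-4-en-1-yl)oxolane F9 as the major isomer; the trans preference is expected to be weaker than in the cobalt reaction, so chromatographic removal of the minor diastereomer has to be planned. Displacement of the iodide of F9 with CsOAc in DMF at 80 °C gives [(2S,5R)-5-(pent-4-en-1-yl)oxolan-2-yl]methyl acetate F10 by an SN2 reaction, and methanolysis of F10 (K2CO3, MeOH) gives 4.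

Further compounds
F1 | step 12 | chlorobis(cyclopentadienyl)[(E)-4-{(2S,5R)-5-(4-methoxy-4-oxobutyl)oxolan-2-yl}but-1-en-3-yn-1-yl]zirconium | COC(=O)CCC[C@@H]1CC[C@@H](C#C/C=C/[Zr](Cl)(C2C=CC=C2)C2C=CC=C2)O1
F2 | step 12 | methyl 4-[(2R,5S)-5-[(E)-4-iodobut-3-en-1-yn-1-yl]oxolan-2-yl]butanoate | COC(=O)CCC[C@@H]1CC[C@@H](C#C/C=C/I)O1
F3 | step 12 | triphenyl(pent-4-en-1-ylidene)phosphorane | C=CCCC=P(c1ccccc1)(c1ccccc1)c1ccccc1
F4 | step 12 | (1Z,3Z)-1-bromoocta-1,3,7-triene | C=CCC/C=C\C=C/Br
F5 | step 12 | 9-[(5Z,7Z)-8-bromoocta-5,7-dien-1-yl]-9-borabicyclo[3.3.1]nonane | Br/C=C\C=C/CCCCB1C2CCCC1CCC2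
F6 | step 9 | tert-butyldimethyl{[(Z)-8-(trimethylsilyl)oct-5-en-7-yn-1-yl]oxy}silane | CC(C)(C)[Si](C)(C)OCCCC/C=C\C#C[Si](C)(C)C
F7 | step 9 | {[(Z)-8-bromooct-5-en-7-yn-1-yl]oxy}(tert-butyl)dimethylsilane | CC(C)(C)[Si](C)(C)OCCCC/C=C\C#CBr
F8 | step 9 | [(1Z,3Z)-1-bromo-8-{[tert-butyl(dimethyl)silyl]oxy}octa-1,3-dien-1-yl]dicyclohexylborane | CC(C)(C)[Si](C)(C)OCCCC/C=C\C=C(/Br)B(C1CCCCC1)C1CCCCC1
F9 | step 2 | (2S,5R)-2-(iodomethyl)-5-(pent-4-en-1-yl)oxolane | C=CCCC[C@@H]1CC[C@@H](CI)O1
F10 | step 2 | [(2S,5R)-5-(pent-4-en-1-yl)oxolan-2-yl]methyl acetate | C=CCCC[C@@H]1CC[C@@H](COC(C)=O)O1
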